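**Retrosynthetic overview**

Numbering: C1 benzylic CH2, C2 acetoxy carbinol, C3–C7 methylenes, C8 free carbinol, C9–C13 n-pentyl. The strategy rests on C8: its two arms (n-pentyl C9–C13 and the C7–C3 chain) are identical over four carbons, so C8 is fixed by reagent control while the C7–C8 bond is made.
C7–C8: (+)-sparteine-directed lithiation of hexyl N,N-diisopropylcarbamate, borylation with the primary C7 pinacol boronate and 1,2-metallate shift. Boron stays at C8 as a masked hydroxyl, so the C2 oxygen can be acetylated first.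
C7–B: iridium-catalysed hydroboration of the C6=C7 alkene. C1–aryl: aryl Grignard opening of (R)-2-(pent-4-enyl)oxirane, whose centre (future C2) comes from hydrolytic kinetic resolution of hepta-1,6-diene monoepoxide.
End game: C2 silyl ether to acetate, C8–B to C8–OH with retention, O-debenzylation. No ring is formed in the route; the benzene ring is bought with its 1,3,5-oxygenation pattern.

Key step: step 8

Assumption: (+)-sparteine is taken as commercially available; the (+)-sparteine surrogate diamine would act in the same sense.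

**Route**

Step 1
Reactants: 1 3-bromo-5-methoxyphenol
Product: 2 1-(benzyloxy)-3-bromo-5-methoxybenzene
Conditions: BnBr (1.1 equiv), K2CO3, DMF, rt
Reagents that add atoms: benzyl bromide, BrCc1ccccc1
Why: Williamson ether synthesis on the phenoxide masks the acidic phenol before any organometallic step and gives a group removable at the end by hydrogenolysis.

Step 2
Reactants: 3 hepta-1,6-diene
Product: 4 rac-2-(pent-4-en-1-yl)oxirane
Conditions: mCPBA (0.4 equiv), NaHCO3, CH2Cl2, 0 °C to rt; excess 3 distilled off and reused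
Reagents that add atoms: meta-chloroperoxybenzoic acid, OOC(=O)c1cccc(Cl)c1
Why: Prilezhaev epoxidation of one of two independent terminal alkenes, with the diene in excess so that bis-epoxidation is held down statistically.

Step 3
Reactants: 4 rac-2-(pent-4-en-1-yl)oxirane
Product: 5 (R)-2-(pent-4-en-1-yl)oxirane
Conditions: (R,R)-(salen)Co(OAc) (trivalent cobalt; salen = N,N'-bis(3,5-di-tert-butylsalicylidene)-1,2-cyclohexanediamine; 0.5 mol %), H2O (0.55 equiv), THF (minimal), 0 °C to rt; distillation
Reagents that add atoms: none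
Why: Jacobsen hydrolytic kinetic resolution, in which the (R,R)-catalyst (the enantiomer that consumes the (S)-oxirane) should hydrolyse the (S)-epoxide to the diol and leave the (R)-epoxide, the future C2 centre, to be distilled off.

Step 4
Reactants: 2 1-(benzyloxy)-3-bromo-5-methoxybenzene; 5 (R)-2-(pent-4-en-1-yl)oxirane
Product: 7 (2R)-1-[3-(benzyloxy)-5-methoxyphenyl]hept-6-en-2-ol, via arylmagnesium bromide 6 (not isolated)
Conditions: 2, Mg, THF, reflux; then CuI (10 mol %), 5, THF, −30 to 0 °C; H2O/aq NH4Cl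
Reagents that add atoms: none
Why: Magnesium insertion gives Grignard reagent 6, and its copper-catalysed SN2 opening of the terminal epoxide at the unsubstituted carbon forms the C1–aryl bond without touching the C–O stereocentre, so (R)-5 gives (R)-7.

Step 5
Reactants: 7 (2R)-1-[3-(benzyloxy)-5-methoxyphenyl]hept-6-en-2-ol
Product: 8 tert-butyl({(2R)-1-[3-(benzyloxy)-5-methoxyphenyl]hept-6-en-2-yl}oxy)dimethylsilane
Conditions: TBSCl, imidazole, DMF, rt
Reagents that add atoms: tert-butyldimethylsilyl chloride, CC(C)(C)[Si](C)(C)Cl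
Why: Imidazole-promoted silylation of the secondary alcohol gives an ether that is inert to organolithiums and MgBr2·OEt2 and is later cleaved by acid without affecting a boronic ester.

Step 6
Reactants: 8 tert-butyl({(2R)-1-[3-(benzyloxy)-5-methoxyphenyl]hept-6-en-2-yl}oxy)dimethylsilane
Product: 9 2-[(6R)-7-[3-(benzyloxy)-5-methoxyphenyl]-6-[(tert-butyldimethylsilyl)oxy]heptyl]-4,4,5,5-tetramethyl-1,3,2-dioxaborolane
Conditions: HBpin (1.2 equiv), [Ir(cod)Cl]2 (1.5 mol %), dppm (3 mol %), CH2Cl2, rt
Reagents that add atoms: pinacolborane, CC1(C)OBOC1(C)C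
Why: Iridium–diphosphine-catalysed hydroboration of an aliphatic terminal alkene with pinacolborane places boron at the terminal carbon (C7) and tolerates silyl and aryl ethers.

Step 7
Reactants: 10 hexan-1-ol
Product: 11 hexyl N,N-diisopropylcarbamate
Conditions: iPr2NC(O)Cl (1.2 equiv), Et3N, CH2Cl2, reflux
Reagents that add atoms: N,N-diisopropylcarbamoyl chloride, CC(C)N(C(C)C)C(Cl)=O
Why: O-Carbamoylation of the primary alcohol installs the hindered carbamate that directs α-lithiation and later serves as the leaving group.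

Step 8
Reactants: 11 hexyl N,N-diisopropylcarbamate; 9 2-[(6R)-7-[3-(benzyloxy)-5-methoxyphenyl]-6-[(tert-butyldimethylsilyl)oxy]heptyl]-4,4,5,5-tetramethyl-1,3,2-dioxaborolane
Product: 14 tert-butyl({(2R,8S)-1-[3-(benzyloxy)-5-methoxyphenyl]-8-(4,4,5,5-tetramethyl-1,3,2-dioxaborolan-2-yl)tridecan-2-yl}oxy)dimethylsilane, via lithiated carbamate 12 (not isolated), via boronate complex 13 (not isolated)
Conditions: 11 (1.4 equiv), (+)-sparteine (1.4 equiv), s-BuLi (1.3 equiv), Et2O, −78 °C, 5 h; 9 (1.0 equiv), −78 °C, 1 h; MgBr2·OEt2 (2 equiv), −78 °C to reflux, 16 h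
Reagents that add atoms: none
Why: s-BuLi·(+)-sparteine removes the pro-R α-proton of 11 (mirror image of the pro-S selectivity established for (−)-sparteine) to give the configurationally stable (R)-lithiated carbamate 12, which attacks the unhindered primary boronate 9 at boron with retention to form ate complex 13. On warming with MgBr2·OEt2 the C7 alkyl group migrates from boron to C8 antiperiplanar to the magnesium-activated carbamate, which departs with inversion, so the C7–C8 bond and the C8 stereocentre form in one stereospecific event. This is the lithiation–borylation reaction, a Matteson-type 1,2-metallate rearrangement of a boronate complex derived from a Hoppe lithiated carbamate; no ring is closed. C8 is controlled by the chiral diamine alone (enantiotopic deprotonation, then retention followed by inversion), independent of the remote C2 centre and of the near-identity of the two arms, and boron ends up where the oxygen of the (S)-carbinol is required. The step needs reaction at boron instead of metalation of the electron-rich arene or the benzylic ether CH2; this is secured by consuming all s-BuLi in forming 12 (carbamate in slight excess) before 9 is added at −78 °C, and the silyl, benzyl and methyl ethers are inert to 12 and to MgBr2·OEt2.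

Step 9
Reactants: 14 tert-butyl({(2R,8S)-1-[3-(benzyloxy)-5-methoxyphenyl]-8-(4,4,5,5-tetramethyl-1,3,2-dioxaborolan-2-yl)tridecan-2-yl}oxy)dimethylsilane
Product: 15 (2R,8S)-1-[3-(benzyloxy)-5-methoxyphenyl]-8-(4,4,5,5-tetramethyl-1,3,2-dioxaborolan-2-yl)tridecan-2-ol
Conditions: HCl (0.5 M in MeOH), 0 °C to rt
Reagents that add atoms: none
Why: Acid-catalysed methanolysis cleaves the secondary silyl ether, while the hindered secondary pinacol boronate and the aryl ethers are stable to dilute acid.

Step 10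
Reactants: 15 (2R,8S)-1-[3-(benzyloxy)-5-methoxyphenyl]-8-(4,4,5,5-tetramethyl-1,3,2-dioxaborolan-2-yl)tridecan-2-ol
Product: 16 (2R,8S)-1-[3-(benzyloxy)-5-methoxyphenyl]-8-(4,4,5,5-tetramethyl-1,3,2-dioxaborolan-2-yl)tridecan-2-yl acetate
Conditions: Ac2O, pyridine, DMAP (cat.), CH2Cl2, rt
Reagents that add atoms: acetic anhydride, CC(=O)OC(C)=O
Why: DMAP-catalysed acylation esterifies the only free hydroxyl (C2) because the C8 oxygen is still masked as the C–B bond, which secures the site selectivity.

Step 11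
Reactants: 16 (2R,8S)-1-[3-(benzyloxy)-5-methoxyphenyl]-8-(4,4,5,5-tetramethyl-1,3,2-dioxaborolan-2-yl)tridecan-2-yl acetate
Product: 17 (2R,8S)-1-[3-(benzyloxy)-5-methoxyphenyl]-8-hydroxytridecan-2-yl acetate
Conditions: NaBO3·4H2O (4 equiv), THF/H2O (1:1), rt
Reagents that add atoms: sodium perborate (used as the tetrahydrate), [Na+].[O-]OB=O
Why: Perborate oxidation of the organoboronate proceeds by 1,2-shift of C8 from boron to oxygen with retention, giving the (S)-carbinol under mildly basic conditions chosen to spare the acetate.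

Step 12
Reactants: 17 (2R,8S)-1-[3-(benzyloxy)-5-methoxyphenyl]-8-hydroxytridecan-2-yl acetate
Product: 18 (2R,8S)-8-hydroxy-1-(3-hydroxy-5-methoxyphenyl)tridecan-2-yl acetate
Conditions: H2 (1 atm), Pd/C (10 wt %), EtOAc, rt
Reagents that add atoms: none
Why: Catalytic hydrogenolysis cleaves the aryl benzyl ether, while the homobenzylic acetate, the secondary alcohol and the methyl ether are not hydrogenolysed.

**Compound list**

1 | 3-bromo-5-methoxyphenol | COc1cc(O)cc(Br)c1 | starting material
2 | 1-(benzyloxy)-3-bromo-5-methoxybenzene | COc1cc(Br)cc(OCc2ccccc2)c1 | intermediate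
3 | hepta-1,6-diene | C=CCCCC=C | starting material
4 | rac-2-(pent-4-en-1-yl)oxirane | C=CCCCC1CO1 | intermediate
5 | (R)-2-(pent-4-en-1-yl)oxirane | C=CCCC[C@@H]1CO1 | intermediate
6 | [3-(benzyloxy)-5-methoxyphenyl]magnesium bromide (formed in the flask) | COc1cc([Mg]Br)cc(OCc2ccccc2)c1 | intermediate
7 | (2R)-1-[3-(benzyloxy)-5-methoxyphenyl]hept-6-en-2-ol | C=CCCC[C@H](Cc1cc(OCc2ccccc2)cc(OC)c1)O | intermediate
8 | tert-butyl({(2R)-1-[3-(benzyloxy)-5-methoxyphenyl]hept-6-en-2-yl}oxy)dimethylsilane | C=CCCC[C@H](Cc1cc(OCc2ccccc2)cc(OC)c1)O[Si](C)(C)C(C)(C)C | intermediate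
9 | 2-[(6R)-7-[3-(benzyloxy)-5-methoxyphenyl]-6-[(tert-butyldimethylsilyl)oxy]heptyl]-4,4,5,5-tetramethyl-1,3,2-dioxaborolane | CC1(C)OB(CCCCC[C@H](Cc2cc(OCc3ccccc3)cc(OC)c2)O[Si](C)(C)C(C)(C)C)OC1(C)C | intermediate
10 | hexan-1-ol | CCCCCCO | starting material
11 | hexyl N,N-diisopropylcarbamate | CCCCCCOC(=O)N(C(C)C)C(C)C | intermediate
12 | (R)-1-lithiohexyl N,N-diisopropylcarbamate, as its (+)-sparteine complex (formed in the flask) | CCCCC[C@@H]([Li])OC(=O)N(C(C)C)C(C)C | intermediate
13 | lithium [(1R)-1-(N,N-diisopropylcarbamoyloxy)hexyl]{(6R)-7-[3-(benzyloxy)-5-methoxyphenyl]-6-[(tert-butyldimethylsilyl)oxy]heptyl}(pinacolato)borate (formed in the flask) | CCCCC[C@@H]([B-]1(CCCCC[C@H](Cc2cc(OCc3ccccc3)cc(OC)c2)O[Si](C)(C)C(C)(C)C)OC(C)(C)C(C)(C)O1)OC(=O)N(C(C)C)C(C)C.[Li+] | intermediate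
14 | tert-butyl({(2R,8S)-1-[3-(benzyloxy)-5-methoxyphenyl]-8-(4,4,5,5-tetramethyl-1,3,2-dioxaborolan-2-yl)tridecan-2-yl}oxy)dimethylsilane | CCCCC[C@H](B1OC(C)(C)C(C)(C)O1)CCCCC[C@H](Cc1cc(OCc2ccccc2)cc(OC)c1)O[Si](C)(C)C(C)(C)C | intermediate
15 | (2R,8S)-1-[3-(benzyloxy)-5-methoxyphenyl]-8-(4,4,5,5-tetramethyl-1,3,2-dioxaborolan-2-yl)tridecan-2-ol | CCCCC[C@H](B1OC(C)(C)C(C)(C)O1)CCCCC[C@H](Cc1cc(OCc2ccccc2)cc(OC)c1)O | intermediate
16 | (2R,8S)-1-[3-(benzyloxy)-5-methoxyphenyl]-8-(4,4,5,5-tetramethyl-1,3,2-dioxaborolan-2-yl)tridecan-2-yl acetate | CCCCC[C@H](B1OC(C)(C)C(C)(C)O1)CCCCC[C@H](Cc1cc(OCc2ccccc2)cc(OC)c1)OC(C)=O | intermediate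
17 | (2R,8S)-1-[3-(benzyloxy)-5-methoxyphenyl]-8-hydroxytridecan-2-yl acetate | CCCCC[C@H](O)CCCCC[C@H](Cc1cc(OCc2ccccc2)cc(OC)c1)OC(C)=O | intermediate
18 | (2R,8S)-8-hydroxy-1-(3-hydroxy-5-methoxyphenyl)tridecan-2-yl acetate (CNP0415796.1) | CCCCC[C@H](O)CCCCC[C@H](Cc1cc(O)cc(OC)c1)OC(C)=O | target

**Step count**

Total steps: 12. Longest linear sequence: 10 steps (steps 2, 3, 4, 5, 6, 8, 9, 10, 11, 12 from hepta-1,6-diene).

**Steps most likely to fail**

1. Step 8. The carbamate is a reluctant leaving group, so the ate complex may revert to its partners on warming instead of rearranging. Residual base may metalate the resorcinol ring or the benzylic ether CH2. Enantioselectivity erodes if the lithiated carbamate warms before it is borylated. Fallback, setting out from 7 and coming back at 17: C8 is taken from the chiral pool and the chains are joined by olefin cross-metathesis. Acetylation of 7 (Ac2O, pyridine, DMAP, CH2Cl2) should give (2R)-1-[3-(benzyloxy)-5-methoxyphenyl]hept-6-en-2-yl acetate F1. Cross-metathesis of F1 with commercial (S)-oct-1-en-3-ol (CCCCC[C@H](O)C=C, 3 equiv; second-generation Grubbs catalyst RuCl2(=CHPh)(H2IMes)(PCy3), CH2Cl2, 40 °C) should give (2R,6E,8S)-1-[3-(benzyloxy)-5-methoxyphenyl]-8-hydroxytridec-6-en-2-yl acetate F2, in which C2 is already acetylated and C8 arrives as the free carbinol. Diimide reduction of the C6=C7 alkene (2-nitrobenzenesulfonyl hydrazide, Et3N, CH2Cl2, rt), which leaves the benzyl ether and acetate alone, returns to 17; step 12 then finishes the route.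

2. Step 11. Basic peroxide may cleave the C2 acetate by acyl transfer while the hindered secondary boronate is oxidised only slowly. Fallback, setting out from 14 and coming back at 18: the boronate is oxidised before any ester is present and C8 is carried as a benzyl ether. Oxidation of 14 (H2O2, NaOH, THF, 0 °C) should give (2R,8S)-1-[3-(benzyloxy)-5-methoxyphenyl]-2-[(tert-butyldimethylsilyl)oxy]tridecan-8-ol F3. Benzylation (NaH, BnBr, Bu4NI, THF) gives tert-butyl({(2R,8S)-8-(benzyloxy)-1-[3-(benzyloxy)-5-methoxyphenyl]tridecan-2-yl}oxy)dimethylsilane F4. TBAF in THF gives (2R,8S)-8-(benzyloxy)-1-[3-(benzyloxy)-5-methoxyphenyl]tridecan-2-ol F5. Ac2O, pyridine and DMAP give (2R,8S)-8-(benzyloxy)-1-[3-(benzyloxy)-5-methoxyphenyl]tridecan-2-yl acetate F6. Hydrogenolysis (H2, Pd/C, EtOAc) removes both benzyl groups and arrives at 18.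

3. Step 2. Over-epoxidation to the bis-epoxide and evaporative loss of the volatile mono-epoxide on separation from excess diene limit supply, and the resolution in step 3 then discards half of what remains. Fallback, setting out from 2 and coming back at 7: C2 is taken from the chiral pool, which also makes its configuration independent of the resolution. Grignard reagent 6 (from 2, Mg, THF) with commercial (S)-epichlorohydrin (CuI cat., THF, −40 °C) should open the epoxide at its CH2 to give (2S)-1-[3-(benzyloxy)-5-methoxyphenyl]-3-chloropropan-2-ol F7. NaOH (aq)/Et2O closes it to (2S)-2-{[3-(benzyloxy)-5-methoxyphenyl]methyl}oxirane F8. But-3-en-1-ylmagnesium bromide (CuI cat., THF, −30 °C) opens F8 at the ring CH2 and returns to 7. No bond to the stereocentre is broken; the descriptor changes from S to R only because the two carbon arms exchange rank.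

**Further compounds**

F1 | step 8 | (2R)-1-[3-(benzyloxy)-5-methoxyphenyl]hept-6-en-2-yl acetate | C=CCCC[C@H](Cc1cc(OCc2ccccc2)cc(OC)c1)OC(C)=O
F2 | step 8 | (2R,6E,8S)-1-[3-(benzyloxy)-5-methoxyphenyl]-8-hydroxytridec-6-en-2-yl acetate | CCCCC[C@H](O)/C=C/CCC[C@H](Cc1cc(OCc2ccccc2)cc(OC)c1)OC(C)=O
F3 | step 11 | (2R,8S)-1-[3-(benzyloxy)-5-methoxyphenyl]-2-[(tert-butyldimethylsilyl)oxy]tridecan-8-ol | CCCCC[C@H](O)CCCCC[C@H](Cc1cc(OCc2ccccc2)cc(OC)c1)O[Si](C)(C)C(C)(C)C
F4 | step 11 | tert-butyl({(2R,8S)-8-(benzyloxy)-1-[3-(benzyloxy)-5-methoxyphenyl]tridecan-2-yl}oxy)dimethylsilane | CCCCC[C@H](OCc1ccccc1)CCCCC[C@H](Cc2cc(OCc3ccccc3)cc(OC)c2)O[Si](C)(C)C(C)(C)C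
F5 | step 11 | (2R,8S)-8-(benzyloxy)-1-[3-(benzyloxy)-5-methoxyphenyl]tridecan-2-ol | CCCCC[C@H](OCc1ccccc1)CCCCC[C@H](Cc2cc(OCc3ccccc3)cc(OC)c2)O
F6 | step 11 | (2R,8S)-8-(benzyloxy)-1-[3-(benzyloxy)-5-methoxyphenyl]tridecan-2-yl acetate | CCCCC[C@H](OCc1ccccc1)CCCCC[C@H](Cc2cc(OCc3ccccc3)cc(OC)c2)OC(C)=O
F7 | step 2 | (2S)-1-[3-(benzyloxy)-5-methoxyphenyl]-3-chloropropan-2-ol | ClC[C@@H](O)Cc1cc(OCc2ccccc2)cc(OC)c1
F8 | step 2 | (2S)-2-{[3-(benzyloxy)-5-methoxyphenyl]methyl}oxirane | C1[C@@H](O1)Cc2cc(OCc3ccccc3)cc(OC)c2
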